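The six-membered ring of the bicyclo[3.2.1]octane (bridging ketone C9, isobutyryl-bearing bridgehead C1, CMe2 C8, prenylated CH C7, CH2 C6, prenylated bridgehead C5) is read as a cyclobutanone (C9, C1, C8, C7) into whose C9–C7 bond the C5=C6 unit of a 1,1-disubstituted alkene has been inserted. A rhodium-catalysed cut-and-sew therefore forms C6–C7 and C5–C9 in one operation and closes both the cyclohexanone and the five-membered ring (C9, C1, C2, C4, C5), because the alkene hangs on C1 through C2 and C4. The precursor is an enantiopure, fully substituted cyclobutanone made by RAMP-hydrazone prenylation and two aldol-type C–C bond formations at C1.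

Key step: step 10

Remark (locants): C1 = bridgehead with isobutyryl, C2 = ring ketone of the two-carbon bridge, C4 = carbinol carbon of that bridge, C5 = prenylated bridgehead, C6 = CH2, C7 = CH-prenyl, C8 = CMe2, C9 = bridging ketone; exo = syn to C9, endo = syn to the C6–C7–C8 bridge.
Remark (target form): the (Z)-γ-hydroxy enone may equilibrate with its five-membered lactol; the open form as drawn is taken as the target.
Remark (work-up): a lithium, potassium or samarium alkoxide or amidate left at the end of a step is taken as protonated on aqueous work-up, the metal leaving as its hydroxide.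

Step 1
Reactants: 1 3,3-dimethylcyclobutan-1-one; 2 (R)-1-amino-2-(methoxymethyl)pyrrolidine (RAMP)
Product: 3 RAMP hydrazone of 3,3-dimethylcyclobutanone
Conditions: neat, 60 °C, then removal of water under vacuum
Reagents that add atoms: none
Why: Hydrazone formation between the ketone and the chiral hydrazine installs the auxiliary that will control C7.

Step 2
Reactants: 3 RAMP hydrazone; 4 1-bromo-3-methylbut-2-ene (prenyl bromide)
Product: 7 (S)-3,3-dimethyl-2-(3-methylbut-2-en-1-yl)cyclobutan-1-one, via lithium azaenolate 5 (not isolated), via prenylated hydrazone 6 (not isolated)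
Conditions: LiN(iPr)2, THF, 0 °C; 4, −100 → −78 °C; then sat. aq. oxalic acid, Et2O, rt
Reagents that add atoms: water, O
Why: RAMP-hydrazone alkylation: the methoxymethyl-chelated lithium azaenolate is attacked by the primary allylic bromide (SN2) on its open face, which for cycloalkanone hydrazones of RAMP should give the (S)-2-alkyl ketone (C7), and biphasic oxalic acid hydrolysis should free the ketone without epimerisation and return the auxiliary.

Step 3
Reactants: 7 (S)-3,3-dimethyl-2-prenylcyclobutanone
Product: 9 (4S)-2-chloro-3,3-dimethyl-4-prenylcyclobutan-1-one, via lithium enolate 8 (not isolated)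
Conditions: LiN(SiMe3)2, THF, −78 °C; NCS, −78 °C
Reagents that add atoms: N-chlorosuccinimide, O=C1CCC(=O)N1Cl
Why: Kinetic deprotonation should take the CH2 (C1) rather than the hindered CH-prenyl carbon, and electrophilic α-chlorination of that enolate marks C1 as the site of the next two enolate formations; the C–Cl configuration is irrelevant.

Step 4
Reactants: 9 α-chloro ketone; 10 2-methylpropanal (isobutyraldehyde)
Product: 13 spiro-epoxy ketone, via lithium chloroenolate 11 (not isolated), via lithium chlorohydrin alkoxide 12 (not isolated)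
Conditions: LiN(iPr)2, THF, −78 °C; 10; −78 → 0 °C
Reagents that add atoms: none
Why: Darzens reaction: the chlorine-bearing carbon is the most acidic α-position, its enolate adds to the aldehyde and the alkoxide closes the epoxide by internal SN2 displacement on warming; the epoxide stereocentres are not needed because C1 is re-enolised in step 8 and the carbinol is oxidised in step 12.

Step 5
Reactants: 14 3-chloro-2-(chloromethyl)prop-1-ene; 15 2-methylprop-1-en-1-ylmagnesium bromide
Product: 16 2-(chloromethyl)-5-methylhexa-1,4-diene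
Conditions: CuI (10 mol%), THF, −30 → 0 °C, 14 in excess
Reagents that add atoms: none
Why: Copper-catalysed Grignard–allylic chloride coupling, in which SN2 and SN2' attack give the same product on this symmetric unit and an excess of 14 limits double substitution.

Step 6
Reactants: 16 2-(chloromethyl)-5-methylhexa-1,4-diene
Product: 18 6-methyl-3-methylidenehept-5-en-1-ol, via allylzinc chloride 17 (not isolated)
Conditions: Zn dust, aq. CH2O, THF/sat. aq. NH4Cl, rt
Reagents that add atoms: formaldehyde, C=O
Why: Barbier-type zinc-mediated hydroxymethylation of an allylic chloride in aqueous medium; both termini of the 2-substituted allylzinc are identical, so only one homoallylic alcohol can form.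

Step 7
Reactants: 18 6-methyl-3-methylidenehept-5-en-1-ol
Product: 19 6-methyl-3-methylidenehept-5-enal
Conditions: Dess–Martin periodinane, NaHCO3, CH2Cl2, 0 °C; used at once
Reagents that add atoms: none
Why: Dess–Martin oxidation under buffered neutral conditions should give the β,γ-unsaturated aldehyde without migration of the double bond into conjugation.

Step 8
Reactants: 13 spiro-epoxy ketone; 19 6-methyl-3-methylidenehept-5-enal
Product: 21 cyclobutanone diol, via samarium enolate 20 (not isolated)
Conditions: SmI2 (2.2 equiv), THF, −78 °C; then 19, −78 °C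
Reagents that add atoms: none
Why: Two single-electron transfers from divalent samarium cleave the Cα–O bond of the α,β-epoxy ketone to a samarium enolate located only at C1, which undergoes a Reformatsky-type aldol addition to 19; the aldehyde should approach planar C1 on the ring face opposite the C7 prenyl group, so the new hydroxyalkyl arm ends trans and the isopropyl carbinol arm cis to prenyl, which sets the quaternary C1 stereocentre.

Step 9
Reactants: 21 cyclobutanone diol
Product: 22 bis(triethylsilyl) ether of 21
Conditions: Et3SiOTf, 2,6-lutidine, CH2Cl2, −78 → −20 °C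
Reagents that add atoms: triethylsilyl trifluoromethanesulfonate, CC[Si](CC)(CC)OS(=O)(=O)C(F)(F)F
Why: Silylation of both hindered secondary alcohols with the silyl triflate removes the retro-aldol liability and leaves C1 without any carbonyl substituent, which matters for the site of C–C cleavage in step 10; the low temperature should keep the ketone from forming an enol silane at C7.

Step 10
Reactants: 22 bis(triethylsilyl) ether (cyclobutanone with the alkene tethered to C1)
Product: 23 bicyclo[3.2.1]octan-8-one bis(triethylsilyl) ether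
Conditions: [Rh(cod)Cl]2 (5 mol%), DTBM-SEGPHOS (12 mol%, matched enantiomer), 1,4-dioxane, 110–130 °C, sealed tube
Reagents that add atoms: none
Why: Monovalent rhodium should insert oxidatively into the less hindered C9–C7 acyl–alkyl bond of the strained ketone (C9–C1 is flanked by a fully substituted carbon), the tethered 1,1-disubstituted alkene then inserts into the Rh–acyl bond to form C9–C5, and C(sp3)–C(sp3) reductive elimination from trivalent rhodium forms C6–C7, driven by release of four-ring strain. The closest known reaction type is the rhodium-catalysed intramolecular olefin carboacylation of cyclobutanones by C–C activation (cut and sew, a formal [4+2]). The five-membered ring (C9, C1, C2, C4, C5) closes by 5-exo migratory insertion and the cyclohexanone ring (C9, C1, C8, C7, C6, C5) by reductive elimination from a seven-membered rhodacycle, a two-carbon ring expansion of the four-membered ketone. C5 is fixed by the two-atom tether from C1 (only one bridgehead configuration is geometrically possible), and C7 is carried through because oxidative addition and reductive elimination at C7 both proceed with retention. The step needs cleavage of C9–C7 rather than C9–C1 and insertion rather than decarbonylation or alkene migration; the carbonyl-free quaternary C1, the chelating reach of the alkene and a bulky bisphosphine should secure this.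

Step 11
Reactants: 23 bicyclic bis(triethylsilyl) ether
Product: 24 bicyclic diol
Conditions: HF·pyridine, pyridine/THF, 0 °C → rt
Reagents that add atoms: none
Why: Fluoride cleavage of both triethylsilyl ethers under buffered acidic conditions, chosen over basic fluoride to avoid retro-aldol opening of the β-hydroxy ketones.

Step 12
Reactants: 24 bicyclic diol
Product: 25 bicyclic trione (C9 and C2 ketones, C1 isobutyryl)
Conditions: Dess–Martin periodinane (3 equiv), NaHCO3, CH2Cl2, rt
Reagents that add atoms: none
Why: Dess–Martin oxidation of both secondary carbinols gives the C2 ketone and the C1 isobutyryl group at once, and the carbinol epimer mixtures converge on one compound.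

Step 13
Reactants: 25 bicyclic trione
Product: 28 C4 tert-butyldimethylsilyloxy trione, via potassium enolate 26 (not isolated), via potassium alkoxide 27 (not isolated)
Conditions: KN(SiMe3)2, THF, −78 °C; 2-(phenylsulfonyl)-3-phenyloxaziridine; then t-BuMe2SiOTf, −78 → 0 °C
Reagents that add atoms: 2-(phenylsulfonyl)-3-phenyloxaziridine, O=S(=O)(c1ccccc1)N1OC1c1ccccc1; tert-butyldimethylsilyl trifluoromethanesulfonate, CC(C)(C)[Si](C)(C)OS(=O)(=O)C(F)(F)F
Why: C4 is the only readily enolisable position (C1 and C5 are quaternary, the isobutyryl methine is shielded), its enolate is hydroxylated by the N-sulfonyloxaziridine (enolate oxidation, oxygen expected on the exo face) and the alkoxide is silylated in the same flask; the C4 configuration is erased in step 16.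

Step 14
Reactants: 29 2-methylbut-3-yn-2-ol
Product: 30 triethyl[(2-methylbut-3-yn-2-yl)oxy]silane
Conditions: Et3SiCl, imidazole, DMF, rt
Reagents that add atoms: chlorotriethylsilane, CC[Si](Cl)(CC)CC
Why: Imidazole-promoted silylation of a tertiary propargylic alcohol.

Step 15
Reactants: 30 silyl ether of 2-methylbut-3-yn-2-ol
Product: 32 4-methyl-4-(triethylsilyloxy)pent-2-ynal, via lithium acetylide 31 (not isolated)
Conditions: n-BuLi, THF, −78 °C; DMF; inverse quench into aq. KH2PO4
Reagents that add atoms: N,N-dimethylformamide, CN(C)C=O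
Why: Formylation of the lithium acetylide with DMF, with an inverse buffered quench to release the ynal without conjugate addition of dimethylamine.

Step 16
Reactants: 28 C4 silyloxy trione; 32 4-methyl-4-(triethylsilyloxy)pent-2-ynal
Product: 34 C4 aldol adduct, via lithium silyloxy enolate 33 (not isolated)
Conditions: LiN(iPr)2, THF, −78 → −40 °C; 32, −78 °C; AcOH quench at −78 °C
Reagents that add atoms: none
Why: Aldol 1,2-addition of the tetrasubstituted α-silyloxy enolate to the ynal; the electrophile should add to C4 on the exo face, away from the C6–C7–C8 bridge and its axial methyl, which places the new carbon exo and the oxygen endo as the C4 stereocentre requires; the carbinol configuration is irrelevant.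

Step 17
Reactants: 34 C4 aldol adduct
Product: 35 ynone
Conditions: Dess–Martin periodinane, NaHCO3, CH2Cl2, 0 °C
Reagents that add atoms: none
Why: Dess–Martin oxidation of the secondary propargylic alcohol to the ynone, with tertiary silyl ethers and alkenes untouched.

Step 18
Reactants: 35 ynone
Product: 36 (Z)-enone bis-silyl ether
Conditions: H2 (1 atm), Pd/CaCO3 poisoned with Pb(OAc)2, quinoline, EtOAc, 0 °C
Reagents that add atoms: none
Why: Lindlar semihydrogenation delivers H2 syn to the alkyne on the poisoned palladium surface to give the (Z)-enone, and the trisubstituted prenyl alkenes should not be reduced.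

Step 19
Reactants: 36 (Z)-enone bis-silyl ether
Product: 37 target
Conditions: HF·pyridine, pyridine/THF, 0 °C → rt
Reagents that add atoms: none
Why: Fluoride cleavage of the tertiary tert-butyldimethylsilyl and triethylsilyl ethers under buffered acidic conditions that avoid retro-Claisen cleavage of the triketone and E/Z isomerisation.

Compound list
1 | 3,3-dimethylcyclobutan-1-one | CC1(C)CC(=O)C1 | starting material
2 | (R)-1-amino-2-(methoxymethyl)pyrrolidine (RAMP) | NN1CCC[C@@H]1COC | starting material
3 | (R)-N-(3,3-dimethylcyclobutylidene)-2-(methoxymethyl)pyrrolidin-1-amine | CC1(C)CC(=NN2CCC[C@@H]2COC)C1 | intermediate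
4 | 1-bromo-3-methylbut-2-ene | CC(C)=CCBr | starting material
5 | lithium azaenolate of 3 | [Li]N(N1CCC[C@@H]1COC)C1=CC(C)(C)C1 | intermediate
6 | RAMP hydrazone of (S)-3,3-dimethyl-2-prenylcyclobutanone (C=N geometry not specified) | CC(C)=CC[C@@H]1C(=NN2CCC[C@@H]2COC)CC1(C)C | intermediate
7 | (S)-3,3-dimethyl-2-(3-methylbut-2-en-1-yl)cyclobutan-1-one | CC(C)=CC[C@@H]1C(=O)CC1(C)C | intermediate
8 | lithium enolate of 7 at the CH2 carbon (C1) | [Li]OC1=CC(C)(C)[C@@H]1CC=C(C)C | intermediate
9 | (4S)-2-chloro-3,3-dimethyl-4-(3-methylbut-2-en-1-yl)cyclobutan-1-one (epimers at the chlorine-bearing carbon) | CC(C)=CC[C@@H]1C(=O)C(Cl)C1(C)C | intermediate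
10 | 2-methylpropanal | CC(C)C=O | starting material
11 | lithium enolate of 9 at the chlorine-bearing carbon | [Li]OC1=C(Cl)C(C)(C)[C@@H]1CC=C(C)C | intermediate
12 | lithium alkoxide of the chlorohydrin from 11 and 10 | CC(C)=CC[C@@H]1C(=O)C(Cl)(C(O[Li])C(C)C)C1(C)C | intermediate
13 | (5S)-6,6-dimethyl-5-(3-methylbut-2-en-1-yl)-2-(propan-2-yl)-1-oxaspiro[2.3]hexan-4-one (mixture at both epoxide carbons) | CC(C)=CC[C@@H]1C(=O)C2(OC2C(C)C)C1(C)C | intermediate
14 | 3-chloro-2-(chloromethyl)prop-1-ene | ClCC(=C)CCl | starting material
15 | 2-methylprop-1-en-1-ylmagnesium bromide | CC(C)=C[Mg]Br | starting material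
16 | 2-(chloromethyl)-5-methylhexa-1,4-diene | ClCC(=C)CC=C(C)C | intermediate
17 | (5-methyl-2-methylidenehex-4-en-1-yl)zinc chloride | Cl[Zn]CC(=C)CC=C(C)C | intermediate
18 | 6-methyl-3-methylidenehept-5-en-1-ol | OCCC(=C)CC=C(C)C | intermediate
19 | 6-methyl-3-methylidenehept-5-enal | O=CCC(=C)CC=C(C)C | intermediate
20 | samarium enolate at C1 carrying the samarium alkoxide of the isopropyl carbinol | I[Sm](I)OC1=C(C(O[Sm](I)I)C(C)C)C(C)(C)[C@@H]1CC=C(C)C | intermediate
21 | (2R,4S)-2-(1-hydroxy-2-methylpropyl)-2-(1-hydroxy-6-methyl-3-methylidenehept-5-en-1-yl)-3,3-dimethyl-4-(3-methylbut-2-en-1-yl)cyclobutan-1-one; hydroxyheptenyl arm trans and hydroxyisobutyl arm cis to prenyl; both carbinol centres as epimer mixtures | CC(C)=CC[C@@H]1C(=O)[C@@](C(O)C(C)C)(C(O)CC(=C)CC=C(C)C)C1(C)C | intermediate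
22 | bis(triethylsilyl) ether of 21 (same ring configuration, carbinol epimers) | CC(C)=CC[C@@H]1C(=O)[C@@](C(O[Si](CC)(CC)CC)C(C)C)(C(O[Si](CC)(CC)CC)CC(=C)CC=C(C)C)C1(C)C | intermediate
23 | bicyclo[3.2.1]octan-8-one (C9 ketone) with C1 CH(OSiEt3)iPr, C2 OSiEt3, C4 H2, C5 prenyl, C7 prenyl anti to the C2–C4 bridge, C8 Me2; epimers at C2 and at the side-chain carbinol | CC(C)=CC[C@@H]1C[C@]2(CC=C(C)C)C(=O)[C@@](C(O[Si](CC)(CC)CC)C(C)C)(C(O[Si](CC)(CC)CC)C2)C1(C)C | intermediate
24 | diol from 23 (C2 OH and C1 CH(OH)iPr, carbinol epimers) | CC(C)=CC[C@@H]1C[C@]2(CC=C(C)C)C(=O)[C@@](C(O)C(C)C)(C(O)C2)C1(C)C | intermediate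
25 | bicyclic trione: C9 and C2 ketones, C1 isobutyryl, C4 H2, C5 and C7 prenyl, C8 Me2 | CC(C)=CC[C@@H]1C[C@]2(CC=C(C)C)C(=O)[C@@](C(=O)C(C)C)(C(=O)C2)C1(C)C | intermediate
26 | potassium enolate of 25 (C2–O, C2=C4) | CC(C)=CC[C@@H]1C[C@]2(CC=C(C)C)C(=O)[C@@](C(=O)C(C)C)(C(O[K])=C2)C1(C)C | intermediate
27 | potassium alkoxide of the C4 exo-hydroxy trione | CC(C)=CC[C@@H]1C[C@]2(CC=C(C)C)C(=O)[C@@](C(=O)C(C)C)(C(=O)[C@H]2O[K])C1(C)C | intermediate
28 | C4 exo-(tert-butyldimethylsilyloxy) trione | CC(C)=CC[C@@H]1C[C@]2(CC=C(C)C)C(=O)[C@@](C(=O)C(C)C)(C(=O)[C@H]2O[Si](C)(C)C(C)(C)C)C1(C)C | intermediate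
29 | 2-methylbut-3-yn-2-ol | CC(C)(O)C#C | starting material
30 | triethyl[(2-methylbut-3-yn-2-yl)oxy]silane | CC(C)(O[Si](CC)(CC)CC)C#C | intermediate
31 | lithium acetylide of 30 | [Li]C#CC(C)(C)O[Si](CC)(CC)CC | intermediate
32 | 4-methyl-4-(triethylsilyloxy)pent-2-ynal | O=CC#CC(C)(C)O[Si](CC)(CC)CC | intermediate
33 | lithium enolate of 28 (C2–O, C2=C4, C4 silyloxy) | CC(C)=CC[C@@H]1C[C@]2(CC=C(C)C)C(=O)[C@@](C(=O)C(C)C)(C(O[Li])=C2O[Si](C)(C)C(C)(C)C)C1(C)C | intermediate
34 | aldol adduct: C4 endo-OSi(t-Bu)Me2, C4 exo-CH(OH)C≡C–CMe2OSiEt3 (carbinol epimers) | CC(C)=CC[C@@H]1C[C@]2(CC=C(C)C)C(=O)[C@@](C(=O)C(C)C)(C(=O)[C@@]2(O[Si](C)(C)C(C)(C)C)C(O)C#CC(C)(C)O[Si](CC)(CC)CC)C1(C)C | intermediate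
35 | ynone: C4 endo-OSi(t-Bu)Me2, C4 exo-C(=O)C≡C–CMe2OSiEt3 | CC(C)=CC[C@@H]1C[C@]2(CC=C(C)C)C(=O)[C@@](C(=O)C(C)C)(C(=O)[C@@]2(O[Si](C)(C)C(C)(C)C)C(=O)C#CC(C)(C)O[Si](CC)(CC)CC)C1(C)C | intermediate
36 | (Z)-enone: C4 endo-OSi(t-Bu)Me2, C4 exo-(Z)-C(=O)CH=CH–CMe2OSiEt3 | CC(C)=CC[C@@H]1C[C@]2(CC=C(C)C)C(=O)[C@@](C(=O)C(C)C)(C(=O)[C@@]2(O[Si](C)(C)C(C)(C)C)C(=O)/C=C\C(C)(C)O[Si](CC)(CC)CC)C1(C)C | intermediate
37 | target: C9 and C2 ketones, C1 isobutyryl, C4 endo-OH and exo-(Z)-4-hydroxy-4-methylpent-2-enoyl, C5 prenyl, C7 prenyl anti to the C2–C4 bridge, C8 Me2 | CC(C)=CC[C@@H]1C[C@]2(CC=C(C)C)C(=O)[C@@](C(=O)C(C)C)(C(=O)[C@@]2(O)C(=O)/C=C\C(C)(C)O)C1(C)C | target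

Total step count: 19. Longest linear sequence: 14 steps (steps 1–4, 8–13, 16–19).

Steps most likely to fail

Step 10. Oxidative addition may go into the C9–C1 bond or be blocked by the crowded ketone, the acyl rhodium intermediate may lose CO to give a cyclopropane, or the hindered 1,1-disubstituted alkene may migrate before it inserts; the alpha-tethered arrangement with cleavage of the distal bond is also the less explored topology of this reaction. The fallback sets out from 22 and comes back at 23 by a different mode of C–C cleavage: on zerovalent nickel (Ni(cod)2, PCy3, toluene, 100 °C) the C9=O and C5=C6 units would first couple by oxidative cyclisation to an oxanickelacyclopentane (C9–C5 bond), the four-membered ring would then open by β-carbon elimination of the less substituted C9–C7 bond, and C6–C7 reductive elimination would close the ring. No acyl metal species is formed, so decarbonylation is excluded, and no new compound arises on this way (F0).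

Step 8. The samarium enolate may be protonated by the enolisable β,γ-unsaturated aldehyde, the aldehyde double bond may move into conjugation, the enolate may lose isobutyraldehyde by retro-aldol, or facial selectivity at C1 may be poor. The fallback sets out from 13 and comes back at 21. The same samarium enolate is trapped with monomeric formaldehyde in THF, which cannot enolise, to give the hydroxymethyl diol F1 (hydroxymethyl trans to prenyl). The primary alcohol is oxidised selectively (TEMPO, PhI(OAc)2, CH2Cl2) to the formyl ketone F2. An indium-mediated Barbier allylation with allylic chloride 16 (indium powder, NaI, THF/H2O), selective for the aldehyde over the ketone, then forms the C2–C4 bond instead of the C1–C2 bond and gives 21.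

Step 16. Removal of the endo C4–H next to the silyloxy group may be slow, so that the isobutyryl methine enolises instead; the aldolate may revert on quench, or the silyl group may migrate to the new alkoxide. The fallback sets out from 25 and comes back at 37. The enolate of 25 is hydroxylated as in step 13 but worked up to the free acyloin F3, which Dess–Martin periodinane oxidises to the C2,C4-diketone F4. SmI2 (2 equiv, THF, −78 °C) reduces F4 to the samarium enediolate, which should add to ynal 32 at the less hindered C4 from the exo face to give the diol F5. Dess–Martin oxidation of the secondary propargylic alcohol gives the hydroxy ynone F6, Lindlar semihydrogenation gives the (Z)-enone triethylsilyl ether F7, and HF·pyridine gives 37.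

Further compounds
F0 | step 10 | none | none
F1 | step 8 | 2-(hydroxymethyl)-2-(1-hydroxy-2-methylpropyl)-3,3-dimethyl-4-prenylcyclobutan-1-one (hydroxymethyl trans to prenyl) | CC(C)=CC[C@@H]1C(=O)[C@@](C(O)C(C)C)(CO)C1(C)C
F2 | step 8 | 2-formyl-2-(1-hydroxy-2-methylpropyl)-3,3-dimethyl-4-prenylcyclobutan-1-one | CC(C)=CC[C@@H]1C(=O)[C@@](C(O)C(C)C)(C=O)C1(C)C
F3 | step 16 | C4 exo-hydroxy trione (free acyloin) | CC(C)=CC[C@@H]1C[C@]2(CC=C(C)C)C(=O)[C@@](C(=O)C(C)C)(C(=O)[C@H]2O)C1(C)C
F4 | step 16 | C2,C4-diketone (tetraone) | CC(C)=CC[C@@H]1C[C@]2(CC=C(C)C)C(=O)[C@@](C(=O)C(C)C)(C(=O)C2=O)C1(C)C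
F5 | step 16 | C4 endo-hydroxy, exo-CH(OH)C≡C–CMe2OSiEt3 diol | CC(C)=CC[C@@H]1C[C@]2(CC=C(C)C)C(=O)[C@@](C(=O)C(C)C)(C(=O)[C@@]2(O)C(O)C#CC(C)(C)O[Si](CC)(CC)CC)C1(C)C
F6 | step 16 | C4 endo-hydroxy ynone | CC(C)=CC[C@@H]1C[C@]2(CC=C(C)C)C(=O)[C@@](C(=O)C(C)C)(C(=O)[C@@]2(O)C(=O)C#CC(C)(C)O[Si](CC)(CC)CC)C1(C)C
F7 | step 16 | side-chain triethylsilyl ether of the target | CC(C)=CC[C@@H]1C[C@]2(CC=C(C)C)C(=O)[C@@](C(=O)C(C)C)(C(=O)[C@@]2(O)C(=O)/C=C\C(C)(C)O[Si](CC)(CC)CC)C1(C)C
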